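**Strategy**

- Retrosynthesis: ring C is opened at O1–C2 and C2–C3 (C2 returns to a one-carbon amide acetal), which leaves a 2-hydroxydeoxybenzoin; the C3–C1' bond to ring B is cut next, and ring B is traced back to a non-aromatic six-membered ketone.
- Enabling feature: around ring B the sequence C1' (carbon arm), C2' (OMe), C3' (pyran carbon), C4' (pyran oxygen) is the CH2–C(=O)–CH2–C(=O) sequence of cyclohexane-1,3-dione. The two carbonyls become C2' and C4', the dione C2 becomes C3', and an α' CH2 becomes C1'.
- Forward: the 2H-pyran ring is annulated onto the dione first. The dihydrochromenone is then joined through C6 to the aldehyde carbon of an aryl glyoxal made from paeonol, and loss of water with double-bond migration aromatizes the carbocycle to ring B without an oxidant.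
- O-Methylation, release of the ring A phenol and a one-carbon insertion with DMF dimethyl acetal close the pyranone (ring C) last.
- Stereochemistry: the target has no stereocentre and no stereogenic acyclic double bond; the two centres created in the aldol stage are uncontrolled and vanish on aromatization.

Key step: step 5

Remark on numbering: the bicyclic fragment is numbered as a 2H-chromene (O1, C2, C3=C4, C4a, C5 to C8, C8a); its C5, C6, C4a and C8a are C2', C1', C3' and C4' of the isoflavone.

Step 1
Reactants: 1 cyclohexane-1,3-dione; 2 3-methylbut-2-enal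
Product: 4 2,2-dimethyl-7,8-dihydro-2H-chromen-5(6H)-one, via Knoevenagel oxatriene 3 (not isolated)
Conditions: ethylenediammonium diacetate (10 mol %), MeOH, rt → 50 °C
Reagents that add atoms: none
Why: Knoevenagel condensation at the dione C2 gives a 1-oxatriene that closes by oxa-6π electrocyclization (the formal 3+3 annulation of 1,3-diones with enals), and the symmetry of the dione allows only one regioisomer.

Step 2
Reactants: 5 1-(2-hydroxy-4-methoxyphenyl)ethanone (paeonol)
Product: 6 1-[4-methoxy-2-(methoxymethoxy)phenyl]ethanone
Conditions: NaH, DMF, 0 °C; MOMCl, 0 °C → rt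
Reagents that add atoms: chloromethyl methyl ether (MOMCl), COCCl
Why: Williamson-type O-alkylation, in which NaH ionizes the chelated phenol far ahead of the methyl ketone and the sodium phenoxide is captured on oxygen by the reactive chloromethyl ether.

Step 3
Reactants: 6 1-[4-methoxy-2-(methoxymethoxy)phenyl]ethanone
Product: 8 2-bromo-1-[4-methoxy-2-(methoxymethoxy)phenyl]ethanone, via silyl enol ether 7 (not isolated)
Conditions: LiN(SiMe3)2, THF, −78 °C; Me3SiCl, −78 → 0 °C; NBS, 0 °C
Reagents that add atoms: N-bromosuccinimide (NBS), O=C1CCC(=O)N1Br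
Why: α-Bromination of a ketone through its silyl enol ether, where the methyl group is the only enolizable position, the enol silane outcompetes the acylated arene for NBS, and no HBr is released, so the MOM acetal should survive and monobromination is expected.

Step 4
Reactants: 8 2-bromo-1-[4-methoxy-2-(methoxymethoxy)phenyl]ethanone
Product: 10 2-[4-methoxy-2-(methoxymethoxy)phenyl]-2-oxoacetaldehyde, via glyoxal hydrate 9 (not isolated)
Conditions: DMSO, NaHCO3, rt; aqueous work-up; toluene azeotrope (Dean–Stark), used at once
Reagents that add atoms: dimethyl sulfoxide (DMSO), CS(C)=O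
Why: Kornblum oxidation, in which the sulfoxide oxygen displaces the activated phenacyl bromide at room temperature and bicarbonate-induced loss of dimethyl sulfide delivers the aldehyde while the buffer keeps HBr away from the MOM acetal; the hydrate formed on work-up is returned to the free aldehyde by azeotropic removal of water.

Step 5
Reactants: 4 2,2-dimethyl-7,8-dihydro-2H-chromen-5(6H)-one; 10 2-[4-methoxy-2-(methoxymethoxy)phenyl]-2-oxoacetaldehyde
Product: 15 2-(5-hydroxy-2,2-dimethyl-2H-chromen-6-yl)-1-[4-methoxy-2-(methoxymethoxy)phenyl]ethanone, via aldol adduct 11 (not isolated), via mesylate 12 (not isolated), via exocyclic enedione 13 (not isolated), via dienone tautomer 14 (not isolated)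
Conditions: LiN(i-Pr)2, THF, −78 °C; 10, −78 °C; MsCl (1.1 equiv), −78 → 0 °C; DBU, 0 °C → rt; aq NH4Cl work-up
Reagents that add atoms: none
Why: Kinetic deprotonation of the vinylogous ester 4 by LiN(i-Pr)2 at −78 °C removes an α' hydrogen at C6 rather than a γ hydrogen at C8 (the regiochemistry exploited in Stork–Danheiser alkylation), and the enolate adds to the aldehyde carbonyl of 10, which is much more electrophilic than the neighbouring aryl ketone and has no enolizable hydrogen, so that the C6–CH(O) bond (the later C1'–C3 bond) forms in a directed aldol addition. The lithium alkoxide of 11 is sulfonylated in the flask to 12, and DBU expels mesylate by an E1cB elimination through the C5 enolate to give the exocyclic 2-ene-1,4-dione 13. In 13 the C7 hydrogens are γ to the aryl ketone, so DBU removes one of them and the dienolate is reprotonated at the exocyclic carbon, which moves the double bond into the ring (14), and enolization of this cyclohexadienone gives the phenol 15, the gain of aromaticity making the sequence irreversible. The closest known reaction type is the aldol condensation at the α' carbon of cyclohexenones and 3-alkoxycyclohexenones followed by base-mediated isoaromatization of the 6-ylidene enone to an ortho-substituted phenol; no ring is closed here, ring B arising by aromatization of a carbocycle that already exists. The two stereocentres of 11 are formed without control and both disappear in 13, so no stereochemical element is needed. Because the glyoxal already holds the oxidation level of the deoxybenzoin, no oxidant or Lewis acid meets the chromene C3=C4 bond, and because the medium stays basic until a buffered work-up the ortho-hydroxy deoxybenzoin cannot cyclodehydrate to a 2-arylbenzofuran.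

Step 6
Reactants: 15 2-(5-hydroxy-2,2-dimethyl-2H-chromen-6-yl)-1-[4-methoxy-2-(methoxymethoxy)phenyl]ethanone
Product: 16 1-[4-methoxy-2-(methoxymethoxy)phenyl]-2-(5-methoxy-2,2-dimethyl-2H-chromen-6-yl)ethanone
Conditions: MeI, K2CO3, acetone, 40 °C
Reagents that add atoms: iodomethane, CI
Why: Williamson O-methylation, in which K2CO3 in acetone ionizes the phenol but not appreciably the deoxybenzoin methylene, so the phenoxide should be methylated on oxygen while the MOM ether and the chromene are inert.

Step 7
Reactants: 16 1-[4-methoxy-2-(methoxymethoxy)phenyl]-2-(5-methoxy-2,2-dimethyl-2H-chromen-6-yl)ethanone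
Product: 17 1-(2-hydroxy-4-methoxyphenyl)-2-(5-methoxy-2,2-dimethyl-2H-chromen-6-yl)ethanone
Conditions: HCl (3 M aq, few equiv), MeOH, 40 °C
Reagents that add atoms: none
Why: Acid-catalysed acetal exchange of the MOM ether with methanol frees the phenol, which is held in a hydrogen bond to the ketone; the ring B oxygen next to the benzylic arm is already a methyl ether, so no benzofuran can form, and 2,2-dimethyl-2H-chromenes tolerate dilute methanolic HCl at mild temperature.

Step 8
Reactants: 17 1-(2-hydroxy-4-methoxyphenyl)-2-(5-methoxy-2,2-dimethyl-2H-chromen-6-yl)ethanone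
Product: 19 7-methoxy-3-(5-methoxy-2,2-dimethyl-2H-chromen-6-yl)-4H-chromen-4-one, via enaminone 18 (not isolated)
Conditions: Me2NCH(OMe)2, toluene, 95 °C
Reagents that add atoms: N,N-dimethylformamide dimethyl acetal, COC(OC)N(C)C
Why: Isoflavone synthesis from a 2-hydroxydeoxybenzoin with an amide acetal, in which condensation at the activated methylene gives the enaminone, the phenol adds to its β carbon (6-endo-trig oxa-Michael addition) and dimethylamine is expelled to give the aromatic pyranone under neutral conditions that leave the chromene untouched.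

**Compound list**

1 | cyclohexane-1,3-dione | O=C1CCCC(=O)C1 | starting material
2 | 3-methylbut-2-enal | CC(C)=CC=O | starting material
3 | 2-(3-methylbut-2-en-1-ylidene)cyclohexane-1,3-dione (Knoevenagel oxatriene) | CC(C)=CC=C1C(=O)CCCC1=O | intermediate
4 | 2,2-dimethyl-7,8-dihydro-2H-chromen-5(6H)-one | CC1(C)C=CC2=C(O1)CCCC2=O | intermediate
5 | 1-(2-hydroxy-4-methoxyphenyl)ethanone (paeonol) | COc1ccc(C(C)=O)c(O)c1 | starting material
6 | 1-[4-methoxy-2-(methoxymethoxy)phenyl]ethanone | COCOc1cc(OC)ccc1C(C)=O | intermediate
7 | {1-[4-methoxy-2-(methoxymethoxy)phenyl]ethenyl}oxy(trimethyl)silane (silyl enol ether) | COCOc1cc(OC)ccc1C(=C)O[Si](C)(C)C | intermediate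
8 | 2-bromo-1-[4-methoxy-2-(methoxymethoxy)phenyl]ethanone | COCOc1cc(OC)ccc1C(=O)CBr | intermediate
9 | 2,2-dihydroxy-1-[4-methoxy-2-(methoxymethoxy)phenyl]ethanone (glyoxal hydrate) | COCOc1cc(OC)ccc1C(=O)C(O)O | intermediate
10 | 2-[4-methoxy-2-(methoxymethoxy)phenyl]-2-oxoacetaldehyde | COCOc1cc(OC)ccc1C(=O)C=O | intermediate
11 | 6-{1-hydroxy-2-[4-methoxy-2-(methoxymethoxy)phenyl]-2-oxoethyl}-2,2-dimethyl-7,8-dihydro-2H-chromen-5(6H)-one (aldol adduct, mixture of diastereomers, present as its lithium alkoxide) | CC1(C)C=CC2=C(O1)CCC(C(O)C(=O)c3ccc(OC)cc3OCOC)C2=O | intermediate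
12 | 1-(2,2-dimethyl-5-oxo-5,6,7,8-tetrahydro-2H-chromen-6-yl)-2-[4-methoxy-2-(methoxymethoxy)phenyl]-2-oxoethyl methanesulfonate (mixture of diastereomers) | CC1(C)C=CC2=C(O1)CCC(C(OS(C)(=O)=O)C(=O)c3ccc(OC)cc3OCOC)C2=O | intermediate
13 | (E)-6-{2-[4-methoxy-2-(methoxymethoxy)phenyl]-2-oxoethylidene}-2,2-dimethyl-7,8-dihydro-2H-chromen-5(6H)-one (E expected; either geometry converges) | CC1(C)C=CC2=C(O1)CC/C(=C\C(=O)c3ccc(OC)cc3OCOC)C2=O | intermediate
14 | 6-{2-[4-methoxy-2-(methoxymethoxy)phenyl]-2-oxoethyl}-2,2-dimethyl-2H-chromen-5(8H)-one (dienone tautomer of 15) | CC1(C)C=CC2=C(O1)CC=C(CC(=O)c3ccc(OC)cc3OCOC)C2=O | intermediate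
15 | 2-(5-hydroxy-2,2-dimethyl-2H-chromen-6-yl)-1-[4-methoxy-2-(methoxymethoxy)phenyl]ethanone | CC1(C)C=Cc2c(O1)ccc(CC(=O)c3ccc(OC)cc3OCOC)c2O | intermediate
16 | 1-[4-methoxy-2-(methoxymethoxy)phenyl]-2-(5-methoxy-2,2-dimethyl-2H-chromen-6-yl)ethanone | CC1(C)C=Cc2c(O1)ccc(CC(=O)c3ccc(OC)cc3OCOC)c2OC | intermediate
17 | 1-(2-hydroxy-4-methoxyphenyl)-2-(5-methoxy-2,2-dimethyl-2H-chromen-6-yl)ethanone | CC1(C)C=Cc2c(O1)ccc(CC(=O)c3ccc(OC)cc3O)c2OC | intermediate
18 | 3-(dimethylamino)-1-(2-hydroxy-4-methoxyphenyl)-2-(5-methoxy-2,2-dimethyl-2H-chromen-6-yl)prop-2-en-1-one (push-pull alkene, geometry not fixed) | CN(C)C=C(C(=O)c1ccc(OC)cc1O)c1ccc2c(c1OC)C=CC(C)(C)O2 | intermediate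
19 | 7-methoxy-3-(5-methoxy-2,2-dimethyl-2H-chromen-6-yl)-4H-chromen-4-one (CNP0240185.0) | COc1ccc2c(=O)c(-c3ccc4c(c3OC)C=CC(C)(C)O4)coc2c1 | target

**Step count**

Total: 8 steps. Longest linear sequence: 7 steps (from 5 through steps 2 to 8); the branch from 1 and 2 joins at step 5.

**Steps most likely to fail**

1. Step 5. Several processes could erode it:
   - equilibration of the kinetic C6 enolate to the C8 dienolate before addition;
   - quenching of the enolate by residual water of hydration or by oligomerized glyoxal;
   - retro-aldol cleavage of the lithium aldolate before sulfonylation;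
   - conjugate addition to the ene-dione;
   - sulfonylation of the newly formed phenoxide by leftover MsCl.

   The fallback moves the oxidation level from the electrophile to a later dehydrogenation and sets out from 4 together with the bromide 8. The C6 lithium enolate of 4 (LiN(i-Pr)2, THF, −78 °C) would be alkylated by 8 to give the 1,4-diketone 6-{2-[4-methoxy-2-(methoxymethoxy)phenyl]-2-oxoethyl}-2,2-dimethyl-7,8-dihydro-2H-chromen-5(6H)-one F1. Its more acidic and less hindered aryl ketone methylene would then be selenylated (LiN(SiMe3)2, PhSeCl, THF, −78 °C) to the α-phenylselanyl ketone F2. Oxidation (H2O2, pyridine, CH2Cl2, 0 °C) would give the selenoxide F3, whose syn elimination can only take the β hydrogen at C6. This delivers the exocyclic enedione 13, where the route is rejoined, and DBU completes the isomerization to 15.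

2. Step 4. The risks are loss of the MOM group if HBr is not scavenged fast enough, bromination or over-oxidation to the arylglyoxylic acid by bromine generated from HBr and DMSO, and incomplete dehydration of the hydrate or oligomerization of the free aldehyde before use. The fallback avoids the bromide altogether and sets out from 6. Condensation with DMF dimethyl acetal (neat, 100 °C) would give the enaminone (E)-3-(dimethylamino)-1-[4-methoxy-2-(methoxymethoxy)phenyl]prop-2-en-1-one F4. Oxidative cleavage of its enamine double bond (NaIO4, THF/H2O, rt) would deliver the glyoxal hydrate 9, where the route is rejoined and the azeotropic drying of step 4 gives 10. This path also bypasses step 3.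

3. Step 8. The risks are slow condensation at the crowded methylene next to the ortho-methoxy group, stalling at the enaminone stage, and competing O-methylation of the ring A phenol by the amide acetal at the temperature needed. The fallback activates the nucleophile instead of the electrophile and sets out from 17. Claisen C-formylation of its dianion (HCO2Et, NaH, THF, 0 °C → rt) would give, after mild acidification, the cyclic hemiacetal 2-hydroxy-7-methoxy-3-(5-methoxy-2,2-dimethyl-2H-chromen-6-yl)chroman-4-one F5. Brief warming in AcOH would dehydrate it to 19, where the route is rejoined.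

Further compounds
F1 | step 5 | 6-{2-[4-methoxy-2-(methoxymethoxy)phenyl]-2-oxoethyl}-2,2-dimethyl-7,8-dihydro-2H-chromen-5(6H)-one (racemic) | CC1(C)C=CC2=C(O1)CCC(CC(=O)c3ccc(OC)cc3OCOC)C2=O
F2 | step 5 | 6-{2-[4-methoxy-2-(methoxymethoxy)phenyl]-2-oxo-1-(phenylselanyl)ethyl}-2,2-dimethyl-7,8-dihydro-2H-chromen-5(6H)-one (mixture of diastereomers) | CC1(C)C=CC2=C(O1)CCC(C([Se]c3ccccc3)C(=O)c4ccc(OC)cc4OCOC)C2=O
F3 | step 5 | 6-{2-[4-methoxy-2-(methoxymethoxy)phenyl]-2-oxo-1-(phenylseleninyl)ethyl}-2,2-dimethyl-7,8-dihydro-2H-chromen-5(6H)-one (mixture of diastereomers) | CC1(C)C=CC2=C(O1)CCC(C([Se](=O)c3ccccc3)C(=O)c4ccc(OC)cc4OCOC)C2=O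
F4 | step 4 | (E)-3-(dimethylamino)-1-[4-methoxy-2-(methoxymethoxy)phenyl]prop-2-en-1-one | COCOc1cc(OC)ccc1C(=O)/C=C/N(C)C
F5 | step 8 | 2-hydroxy-7-methoxy-3-(5-methoxy-2,2-dimethyl-2H-chromen-6-yl)chroman-4-one (mixture of diastereomers) | COc1ccc2c(c1)OC(O)C(c1ccc3c(c1OC)C=CC(C)(C)O3)C2=O
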